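**Plan**
- Retrosynthesis cuts the lactol bond O1–C2 and the C2–C3 bond (C2 is a formyl carbon added to a ketone enolate), then C4–C4a (aryl anion plus Weinreb amide), giving a ring-A bromophenol and an (S)-3-aryl-3-silyloxypropanoyl unit.
- Ring A bears six substituents: the C6 and C8a oxygens are para, with the C7 oxygen and C8 methyl between them. These four carbons are the C4, C1, C3 and C2 of a squarate-derived 4-alkoxycyclobutenone, and C5–O with C4a–H is a 1-alkoxyvinyl group, so ring A is cut at C4a–C8a.
- Forward: diisopropyl squarate → methylcyclobutenedione → 4-(1-isopropoxyvinyl)-4-methoxycyclobutenone → thermal ring expansion to the ring-A phenol (first ring formed).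
- The free C8a–OH is kept distinct as a pivalate while C4a is brominated and the C5/C7 isopropyl ethers are exchanged for benzyl. The C4a anion is then joined to the side chain, and C3 formylation closes ring C through the only free phenol, which fixes the lactol regiochemistry.
- Stereochemistry: the (S)-carbinol comes from Noyori transfer hydrogenation of a β-keto ester. C2 and C3 are labile and settle by equilibration.

Key step: step 3

Assumption: C2 (lactol, ring–chain tautomerism) and C3 (enolisable, between the ketone and the masked aldehyde) are configurationally labile, so the (2S,3R) arrangement is taken to be the thermodynamically preferred one for the fixed (S)-carbinol and is reached by equilibration, not by kinetic control.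

**Route**

Step 1
Reactants: 1 diisopropyl squarate
Product: 3 3-isopropoxy-4-methylcyclobut-3-ene-1,2-dione, via hydroxycyclobutenone adduct 2 (not isolated)
Conditions: MeLi, THF, −78 °C; aq NH4Cl; crude in CH2Cl2, conc. HCl (cat.), rt
Reagents that add atoms: methyllithium, [Li]C
Why: 1,2-Addition of the organolithium to one squarate carbonyl, then acid-promoted allylic transposition with loss of isopropanol, is the standard squarate-to-alkylcyclobutenedione sequence.

Step 2
Reactants: 4 isopropyl vinyl ether; 3 3-isopropoxy-4-methylcyclobut-3-ene-1,2-dione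
Product: 7 3-isopropoxy-4-(1-isopropoxyvinyl)-4-methoxy-2-methylcyclobut-2-en-1-one (racemic), via 1-isopropoxyvinyllithium 5 (not isolated), via lithium alkoxide adduct 6 (not isolated)
Conditions: 4 (1.5 equiv), t-BuLi (1.3 equiv), THF, −78 → 0 °C; then 3, −78 °C; then MeOTf, −78 → 0 °C; aq NaHCO3, Et3N-deactivated silica
Reagents that add atoms: methyl trifluoromethanesulfonate, COS(=O)(=O)C(F)(F)F
Why: α-Lithiation of the vinyl ether, 1,2-addition to the more electrophilic carbonyl (the one beside the isopropoxy-bearing carbon, which is not a vinylogous ester) and in situ O-methylation of the tertiary alkoxide is the usual entry to 4-alkenyl-4-alkoxycyclobutenones; the new quaternary centre is racemic and is lost in step 3.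

Step 3
Reactants: 7 3-isopropoxy-4-(1-isopropoxyvinyl)-4-methoxy-2-methylcyclobut-2-en-1-one
Product: 10 3,5-diisopropoxy-4-methoxy-2-methylphenol, via dienylketene 8 (not isolated), via cyclohexadienone tautomer 9 (not isolated)
Conditions: PhMe (degassed, 0.05 M), 110 °C, argon
Reagents that add atoms: none
Why: Heating opens the strained cyclobutenone by a thermal conrotatory 4π electrocyclic cleavage of the C1–C4 bond to dienylketene 8; the C4 methoxy donor rotates outward, which places the 1-isopropoxyvinyl group inward, next to the ketene. A thermally allowed disrotatory 6π electrocyclisation then joins the ketene carbon (future C8a) to the vinyl CH2 terminus (future C4a), closing six-membered ring A as dienone 9, and enolisation aromatises it to the free C8a phenol. The closest known reaction type is the Moore rearrangement of squarate-derived 4-alkenyl-4-alkoxycyclobutenones to hydroquinone monoethers. No stereocentre is formed, since the racemic quaternary carbon of 7 becomes the planar C6 of the arene. The selectivity needed is regiochemical and torquoselective, and both are built into 7: its connectivity fixes methyl at C8, isopropoxy at C7 and C5 and methoxy at C6 with only C4a unsubstituted, and because C4 carries OMe instead of OH a ketene of the wrong geometry has no lactonisation exit and can only revert and re-open productively.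

Step 4
Reactants: 10 3,5-diisopropoxy-4-methoxy-2-methylphenol
Product: 11 3,5-diisopropoxy-4-methoxy-2-methylphenyl pivalate
Conditions: PivCl, Et3N, DMAP (cat.), CH2Cl2, 0 °C → rt
Reagents that add atoms: pivaloyl chloride, CC(C)(C)C(Cl)=O
Why: Esterification of the single free phenol (the C8a oxygen) keeps it distinct from the C5 and C7 oxygens in a group that tolerates NBS, BCl3 and carbonate base.

Step 5
Reactants: 11 3,5-diisopropoxy-4-methoxy-2-methylphenyl pivalate
Product: 12 2-bromo-3,5-diisopropoxy-4-methoxy-6-methylphenyl pivalate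
Conditions: NBS, MeCN, 0 °C, dark
Reagents that add atoms: N-bromosuccinimide, O=C1CCC(=O)N1Br
Why: Electrophilic aromatic bromination can only take the one unsubstituted ring carbon (C4a), which is ortho and para to alkoxy groups.

Step 6
Reactants: 12 2-bromo-3,5-diisopropoxy-4-methoxy-6-methylphenyl pivalate
Product: 13 2-bromo-3,5-dihydroxy-4-methoxy-6-methylphenyl pivalate
Conditions: BCl3 (3 equiv), CH2Cl2, −78 → 0 °C; H2O
Reagents that add atoms: none
Why: Lewis-acid ether cleavage with BCl3 removes secondary (isopropyl) aryl ethers much faster than the methyl ether and should spare the pivalate and the aryl bromide.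

Step 7
Reactants: 13 2-bromo-3,5-dihydroxy-4-methoxy-6-methylphenyl pivalate
Product: 14 3,5-bis(benzyloxy)-2-bromo-4-methoxy-6-methylphenyl pivalate
Conditions: BnBr, K2CO3, DMF, rt → 50 °C, argon
Reagents that add atoms: benzyl bromide, BrCc1ccccc1
Why: Williamson etherification of the two phenols; with C4a blocked by bromine no C-benzylation is possible, and the hindered pivalate, meta to both phenols, should not migrate.

Step 8
Reactants: 14 3,5-bis(benzyloxy)-2-bromo-4-methoxy-6-methylphenyl pivalate
Product: 15 3,5-bis(benzyloxy)-2-bromo-4-methoxy-6-methylphenol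
Conditions: i-Bu2AlH (2.5 equiv), CH2Cl2, −78 °C; aq Rochelle salt
Reagents that add atoms: none
Why: Hydride reduction of the aryl ester frees the C8a phenol without affecting benzyl ethers or the aryl bromide.

Step 9
Reactants: 16 4'-(benzyloxy)acetophenone
Product: 17 ethyl 3-[4-(benzyloxy)phenyl]-3-oxopropanoate
Conditions: NaH, (EtO)2CO, THF, reflux; aq HCl
Reagents that add atoms: diethyl carbonate, CCOC(=O)OCC
Why: Crossed Claisen condensation of the ketone enolate with the non-enolisable carbonate, driven by deprotonation of the β-keto ester formed.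

Step 10
Reactants: 17 ethyl 3-[4-(benzyloxy)phenyl]-3-oxopropanoate
Product: 18 ethyl (S)-3-[4-(benzyloxy)phenyl]-3-hydroxypropanoate
Conditions: RuCl[(S,S)-TsDPEN](p-cymene) (1 mol%), HCO2H–Et3N (5:2), DMF, 40 °C
Reagents that add atoms: none
Why: Noyori asymmetric transfer hydrogenation of the aryl ketone; the (S,S)-diamine catalyst should deliver hydride to the face that gives the (S)-carbinol, as for aryl alkyl ketones in general, and this centre becomes the carbinol stereocentre of the target.

Step 11
Reactants: 18 ethyl (S)-3-[4-(benzyloxy)phenyl]-3-hydroxypropanoate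
Product: 19 ethyl (S)-3-[4-(benzyloxy)phenyl]-3-[(tert-butyldimethylsilyl)oxy]propanoate
Conditions: TBSCl, imidazole, DMF, rt
Reagents that add atoms: tert-butyldimethylsilyl chloride, CC(C)(C)[Si](C)(C)Cl
Why: Imidazole-promoted silylation protects the secondary alcohol for the organometallic steps without touching the stereocentre.

Step 12
Reactants: 19 ethyl (S)-3-[4-(benzyloxy)phenyl]-3-[(tert-butyldimethylsilyl)oxy]propanoate
Product: 20 (S)-3-[4-(benzyloxy)phenyl]-3-[(tert-butyldimethylsilyl)oxy]-N-methoxy-N-methylpropanamide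
Conditions: MeNH(OMe)·HCl, i-PrMgCl, THF, −20 → 0 °C
Reagents that add atoms: N,O-dimethylhydroxylamine hydrochloride, CNOC.Cl
Why: Direct aminolysis of the ester by the chloromagnesium amide (Weinreb amide formation) proceeds at low temperature, where the β-silyloxy ester should not eliminate.

Step 13
Reactants: 15 3,5-bis(benzyloxy)-2-bromo-4-methoxy-6-methylphenol; 20 (S)-3-[4-(benzyloxy)phenyl]-3-[(tert-butyldimethylsilyl)oxy]-N-methoxy-N-methylpropanamide
Product: 22 (S)-1-[2,4-bis(benzyloxy)-6-hydroxy-3-methoxy-5-methylphenyl]-3-[4-(benzyloxy)phenyl]-3-[(tert-butyldimethylsilyl)oxy]propan-1-one, via dilithiated phenoxide 21 (not isolated)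
Conditions: 15, MeLi (1.0 equiv), THF, −78 °C; t-BuLi (2.0 equiv), −78 °C; then 20, −78 → −30 °C; aq NH4Cl
Reagents that add atoms: none
Why: Deprotonation and bromine–lithium exchange give the ortho-lithiated lithium phenoxide, which adds to the Weinreb amide to a chelated tetrahedral intermediate that releases the ketone only on work-up (Weinreb ketone synthesis), forming C4–C4a and leaving the silyloxy stereocentre untouched.

Step 14
Reactants: 22 (S)-1-[2,4-bis(benzyloxy)-6-hydroxy-3-methoxy-5-methylphenyl]-3-[4-(benzyloxy)phenyl]-3-[(tert-butyldimethylsilyl)oxy]propan-1-one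
Product: 24 (2S,3R)-5,7-bis(benzyloxy)-3-[(S)-[4-(benzyloxy)phenyl][(tert-butyldimethylsilyl)oxy]methyl]-2-hydroxy-6-methoxy-8-methylchroman-4-one, via open keto aldehyde 23 (not isolated)
Conditions: LiN(SiMe3)2 (2.3 equiv), THF, −78 °C; HCO2CH2CF3 (1.3 equiv), −78 °C; AcOH, −78 °C → rt
Reagents that add atoms: 2,2,2-trifluoroethyl formate, O=COCC(F)(F)F
Why: Crossed Claisen formylation of the phenoxide–enolate dianion gives keto aldehyde 23, whose only free phenol (C8a–OH) adds to the aldehyde on acidification (the classical o-hydroxyaryl ketone to 2-hydroxychromanone route), so ring C can close in one sense only; C2 and C3 form under equilibrating conditions (ring–chain tautomerism, enolisation) and should settle in the 2,3-trans arrangement favoured thermodynamically for the fixed (S)-carbinol.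

Step 15
Reactants: 24 (2S,3R)-5,7-bis(benzyloxy)-3-[(S)-[4-(benzyloxy)phenyl][(tert-butyldimethylsilyl)oxy]methyl]-2-hydroxy-6-methoxy-8-methylchroman-4-one
Product: 25 (2S,3R)-5,7-bis(benzyloxy)-3-[(S)-[4-(benzyloxy)phenyl](hydroxy)methyl]-2-hydroxy-6-methoxy-8-methylchroman-4-one
Conditions: HF·pyridine, pyridine, THF, 0 °C → rt; pH 7 phosphate buffer
Reagents that add atoms: none
Why: Fluoride-driven Si–O cleavage (silyl ether deprotection) under pyridine-buffered conditions should leave benzyl ethers and the lactol intact, with C2 and C3 staying under the same thermodynamic control.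

Step 16
Reactants: 25 (2S,3R)-5,7-bis(benzyloxy)-3-[(S)-[4-(benzyloxy)phenyl](hydroxy)methyl]-2-hydroxy-6-methoxy-8-methylchroman-4-one
Product: 26 (2S,3R)-2,5,7-trihydroxy-3-[(S)-hydroxy(4-hydroxyphenyl)methyl]-6-methoxy-8-methylchroman-4-one (CNP0141808.1)
Conditions: H2 (1 atm), 10% Pd/C, EtOAc, rt
Reagents that add atoms: none
Why: Catalytic hydrogenolysis of the three aryl benzyl ethers under neutral conditions, where a free secondary benzylic alcohol is normally retained, releases the phenols with no further reagent; the lactol is already closed through O1, and C2/C3 should remain at their equilibrium configuration.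

**Compound list**

1 | diisopropyl squarate | CC(C)OC1=C(OC(C)C)C(=O)C1=O | starting material
2 | 4-hydroxy-2,3-diisopropoxy-4-methylcyclobut-2-en-1-one (racemic) | CC(C)OC1=C(OC(C)C)C(C)(O)C1=O | intermediate
3 | 3-isopropoxy-4-methylcyclobut-3-ene-1,2-dione | CC(C)OC1=C(C)C(=O)C1=O | intermediate
4 | isopropyl vinyl ether | C=COC(C)C | starting material
5 | 1-isopropoxyvinyllithium | [Li]C(=C)OC(C)C | intermediate
6 | lithium alkoxide of 4-hydroxy-3-isopropoxy-4-(1-isopropoxyvinyl)-2-methylcyclobut-2-en-1-one (racemic) | [Li]OC1(C(=C)OC(C)C)C(OC(C)C)=C(C)C1=O | intermediate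
7 | 3-isopropoxy-4-(1-isopropoxyvinyl)-4-methoxy-2-methylcyclobut-2-en-1-one (racemic) | CC(C)OC(=C)C1(OC)C(OC(C)C)=C(C)C1=O | intermediate
8 | (3Z)-3,5-diisopropoxy-4-methoxy-2-methylhexa-1,3,5-trien-1-one | O=C=C(C)/C(OC(C)C)=C(\C(=C)OC(C)C)OC | intermediate
9 | 3,5-diisopropoxy-4-methoxy-2-methylcyclohexa-2,4-dien-1-one | O=C1CC(OC(C)C)=C(OC)C(OC(C)C)=C1C | intermediate
10 | 3,5-diisopropoxy-4-methoxy-2-methylphenol | CC(C)Oc1cc(O)c(C)c(OC(C)C)c1OC | intermediate
11 | 3,5-diisopropoxy-4-methoxy-2-methylphenyl pivalate | CC(C)Oc1cc(OC(=O)C(C)(C)C)c(C)c(OC(C)C)c1OC | intermediate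
12 | 2-bromo-3,5-diisopropoxy-4-methoxy-6-methylphenyl pivalate | CC(C)Oc1c(Br)c(OC(=O)C(C)(C)C)c(C)c(OC(C)C)c1OC | intermediate
13 | 2-bromo-3,5-dihydroxy-4-methoxy-6-methylphenyl pivalate | COc1c(O)c(Br)c(OC(=O)C(C)(C)C)c(C)c1O | intermediate
14 | 3,5-bis(benzyloxy)-2-bromo-4-methoxy-6-methylphenyl pivalate | COc1c(OCc2ccccc2)c(Br)c(OC(=O)C(C)(C)C)c(C)c1OCc1ccccc1 | intermediate
15 | 3,5-bis(benzyloxy)-2-bromo-4-methoxy-6-methylphenol | COc1c(OCc2ccccc2)c(Br)c(O)c(C)c1OCc1ccccc1 | intermediate
16 | 4'-(benzyloxy)acetophenone | CC(=O)c1ccc(OCc2ccccc2)cc1 | starting material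
17 | ethyl 3-[4-(benzyloxy)phenyl]-3-oxopropanoate | CCOC(=O)CC(=O)c1ccc(OCc2ccccc2)cc1 | intermediate
18 | ethyl (S)-3-[4-(benzyloxy)phenyl]-3-hydroxypropanoate | CCOC(=O)C[C@H](O)c1ccc(OCc2ccccc2)cc1 | intermediate
19 | ethyl (S)-3-[4-(benzyloxy)phenyl]-3-[(tert-butyldimethylsilyl)oxy]propanoate | CCOC(=O)C[C@H](O[Si](C)(C)C(C)(C)C)c1ccc(OCc2ccccc2)cc1 | intermediate
20 | (S)-3-[4-(benzyloxy)phenyl]-3-[(tert-butyldimethylsilyl)oxy]-N-methoxy-N-methylpropanamide | CON(C)C(=O)C[C@H](O[Si](C)(C)C(C)(C)C)c1ccc(OCc2ccccc2)cc1 | intermediate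
21 | lithium 3,5-bis(benzyloxy)-2-lithio-4-methoxy-6-methylphenoxide | COc1c(OCc2ccccc2)c([Li])c(O[Li])c(C)c1OCc1ccccc1 | intermediate
22 | (S)-1-[2,4-bis(benzyloxy)-6-hydroxy-3-methoxy-5-methylphenyl]-3-[4-(benzyloxy)phenyl]-3-[(tert-butyldimethylsilyl)oxy]propan-1-one | COc1c(OCc2ccccc2)c(C(=O)C[C@H](O[Si](C)(C)C(C)(C)C)c2ccc(OCc3ccccc3)cc2)c(O)c(C)c1OCc1ccccc1 | intermediate
23 | (3S)-1-[2,4-bis(benzyloxy)-6-hydroxy-3-methoxy-5-methylphenyl]-3-[4-(benzyloxy)phenyl]-3-[(tert-butyldimethylsilyl)oxy]-2-formylpropan-1-one (open keto aldehyde; C2 epimers and enol form) | COc1c(OCc2ccccc2)c(C(=O)C(C=O)[C@H](O[Si](C)(C)C(C)(C)C)c2ccc(OCc3ccccc3)cc2)c(O)c(C)c1OCc1ccccc1 | intermediate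
24 | (2S,3R)-5,7-bis(benzyloxy)-3-[(S)-[4-(benzyloxy)phenyl][(tert-butyldimethylsilyl)oxy]methyl]-2-hydroxy-6-methoxy-8-methylchroman-4-one | COc1c(OCc3ccccc3)c(C)c2c(c1OCc1ccccc1)C(=O)[C@H]([C@H](O[Si](C)(C)C(C)(C)C)c1ccc(OCc3ccccc3)cc1)[C@@H](O)O2 | intermediate
25 | (2S,3R)-5,7-bis(benzyloxy)-3-[(S)-[4-(benzyloxy)phenyl](hydroxy)methyl]-2-hydroxy-6-methoxy-8-methylchroman-4-one | COc1c(OCc3ccccc3)c(C)c2c(c1OCc1ccccc1)C(=O)[C@H]([C@H](O)c1ccc(OCc3ccccc3)cc1)[C@@H](O)O2 | intermediate
26 | (2S,3R)-2,5,7-trihydroxy-3-[(S)-hydroxy(4-hydroxyphenyl)methyl]-6-methoxy-8-methylchroman-4-one | COc1c(O)c(C)c2c(c1O)C(=O)[C@H]([C@H](O)c1ccc(O)cc1)[C@@H](O)O2 | target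

**Step count**

Total: 16 steps. Longest linear sequence: 12 steps (steps 1–8, then 13–16, from diisopropyl squarate); the ring-B branch (steps 9–12) adds 4 steps before the coupling.

**Steps most likely to fail**

Step 14 (formylation and lactolisation). The electron-rich phenoxide–enolate may expel silanolate from the β-carbon (E1cB) faster than it is formylated, or formylation may go to oxygen. The fallback avoids a basic enolate. It sets out from 22: TMSOTf and Et3N in CH2Cl2 at 0 °C should give the aryl trimethylsilyl ether–(Z)-trimethylsilyl enol ether F1 by soft enolisation. A Mukaiyama-type reaction of F1 with HC(OMe)3 and BF3·OEt2 at −78 °C would then attach C2 as an acetal, the aryl O–Si bond falling on aqueous work-up, to give the phenolic β-keto dimethyl acetal F2. Mild aqueous acid (AcOH–H2O–THF) should exchange the acetal for the lactol through the free C8a phenol, rejoining the route at 24.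

Step 13 (aryl anion plus Weinreb amide). The doubly lithiated, doubly flanked aryl nucleophile may add slowly and instead deprotonate the amide α-CH2, which would trigger β-elimination of silanolate, or simply be quenched. The fallback masks the phenol so that an ordinary mono-lithio species is used. It sets out from 15: allyl bromide and K2CO3 in DMF give the allyl 3,5-bis(benzyloxy)-2-bromo-4-methoxy-6-methylphenyl ether F3. Bromine–lithium exchange with n-BuLi at −78 °C and addition to 20 give the O-allyl ketone F4, and Pd(PPh3)4 with morpholine in THF removes the allyl group to return to 22.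

Step 15 (desilylation). Under the HF conditions the lactol may lose water to the chromone, or the carbinol may be lost by β-elimination or retro-aldol cleavage through the readily enolised, non-chelated C4 ketone. The fallback reverses the unmasking order so that silicon is removed from a ketone chelated by the C5 hydroxyl, which lowers C3–H acidity. It sets out from 24: hydrogenolysis (H2, Pd/C, EtOAc) gives the tert-butyldimethylsilyl ether of the target F5, and a neutral fluoride source (Et3N·3HF, MeCN, rt) then leads directly to 26.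

**Further compounds**

F1 | step 14 | (S,Z)-[1-[2,4-bis(benzyloxy)-3-methoxy-5-methyl-6-(trimethylsilyloxy)phenyl]-3-[4-(benzyloxy)phenyl]-3-[(tert-butyldimethylsilyl)oxy]prop-1-en-1-yl]oxy-trimethylsilane | COc1c(OCc2ccccc2)c(/C(O[Si](C)(C)C)=C/[C@H](O[Si](C)(C)C(C)(C)C)c2ccc(OCc3ccccc3)cc2)c(O[Si](C)(C)C)c(C)c1OCc1ccccc1
F2 | step 14 | (3S)-1-[2,4-bis(benzyloxy)-6-hydroxy-3-methoxy-5-methylphenyl]-3-[4-(benzyloxy)phenyl]-3-[(tert-butyldimethylsilyl)oxy]-2-(dimethoxymethyl)propan-1-one (C2 epimers) | COc1c(OCc2ccccc2)c(C(=O)C(C(OC)OC)[C@H](O[Si](C)(C)C(C)(C)C)c2ccc(OCc3ccccc3)cc2)c(O)c(C)c1OCc1ccccc1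
F3 | step 13 | allyl 3,5-bis(benzyloxy)-2-bromo-4-methoxy-6-methylphenyl ether | COc1c(OCc2ccccc2)c(Br)c(OCC=C)c(C)c1OCc1ccccc1
F4 | step 13 | (S)-1-[2-(allyloxy)-4,6-bis(benzyloxy)-5-methoxy-3-methylphenyl]-3-[4-(benzyloxy)phenyl]-3-[(tert-butyldimethylsilyl)oxy]propan-1-one | COc1c(OCc2ccccc2)c(C(=O)C[C@H](O[Si](C)(C)C(C)(C)C)c2ccc(OCc3ccccc3)cc2)c(OCC=C)c(C)c1OCc1ccccc1
F5 | step 15 | (2S,3R)-3-[(S)-[(tert-butyldimethylsilyl)oxy](4-hydroxyphenyl)methyl]-2,5,7-trihydroxy-6-methoxy-8-methylchroman-4-one | COc1c(O)c(C)c2c(c1O)C(=O)[C@H]([C@H](O[Si](C)(C)C(C)(C)C)c1ccc(O)cc1)[C@@H](O)O2
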